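The dimer is cut at the interflavan bond between C4 of the upper ring C and C6 of the lower ring A. Both halves are the same 2,3-cis-3,4-trans flavan, so one benzyl-protected 3,4-epoxyflavan (oxirane cis to the 2-aryl group) is used twice: water opens it to the lower diol, which is acetylated and brominated at C6 (ortho to O7, para to O1), and a nickel/titanocene reductive coupling joins a second epoxide molecule to this aryl bromide. That one operation cleaves the benzylic C4–O bond, forms C4–C6 trans to the released 3-OH, fixes the linkage site and stops at the dimer. Deacetylation and hydrogenolysis complete the route.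

Key step: step 11

Assumption: (R)-t-BuPyOx is taken to be the ligand antipode that gives the 2S flavanone; should a trial run show the opposite sense, (S)-t-BuPyOx is used and nothing else changes.

Step 1
Reactants: 1 2,3,4-trihydroxyacetophenone (gallacetophenone)
Product: 2 3,4-bis(benzyloxy)-2-hydroxyacetophenone
Conditions: BnBr (2.1 equiv), K2CO3 (2.2 equiv), acetone, reflux
Reagents that add atoms: benzyl bromide BrCc1ccccc1
Why: Williamson etherification in which the 2-OH, tied up in a hydrogen bond to the acetyl oxygen, is the least acidic and least nucleophilic phenol, so a weak base and two equivalents of benzyl bromide should alkylate only O3 and O4.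

Step 2
Reactants: 2 3,4-bis(benzyloxy)-2-hydroxyacetophenone; 3 N,N-dimethylformamide dimethyl acetal
Product: 5 7,8-bis(benzyloxy)chromone, via enaminone 4 (not isolated)
Conditions: 3 (2 equiv), toluene, 100 °C; evaporate; then conc. aq HCl, CH2Cl2, rt
Reagents that add atoms: none
Why: Condensation of the methyl ketone with the formamide acetal gives the enaminone, and acid then triggers conjugate addition of the 2-OH and loss of dimethylamine (addition–elimination chromone annulation), closing ring C and supplying C2 without affecting the benzyl ethers.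

Step 3
Reactants: 5 7,8-bis(benzyloxy)chromone; 6 3,4-bis(benzyloxy)phenylboronic acid
Product: 7 (2S)-7,8,3',4'-tetrakis(benzyloxy)flavanone
Conditions: Pd(OCOCF3)2 (5 mol%), (R)-t-BuPyOx (6 mol%), NH4PF6 (30 mol%), H2O (5 equiv), 6 (2 equiv), ClCH2CH2Cl, 60 °C; ee checked by chiral HPLC, no basic work-up
Reagents that add atoms: none
Why: Enantioselective palladium-catalysed conjugate addition of an arylboronic acid to a chromone: transmetalation gives a cationic aryl–palladium–PyOx complex that inserts the C2=C3 bond on the face chosen by the ligand, which sets C2 as S, and the palladium enolate is protonated by water under conditions free of base, so no retro-oxa-Michael racemisation is expected.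

Step 4
Reactants: 7 (2S)-7,8,3',4'-tetrakis(benzyloxy)flavanone
Product: 8 (2S,4S)-7,8,3',4'-tetrakis(benzyloxy)flavan-4-ol (4-OH cis to the 2-aryl group)
Conditions: NaBH4, THF–MeOH (4:1), −10 to 0 °C; aq NH4Cl quench
Reagents that add atoms: none
Why: Borohydride 1,2-reduction of the ketone, with axial hydride delivery expected to give mainly the 2,4-cis alcohol; the C4 configuration is of no consequence because C4 becomes sp2 in step 5, and the low temperature and short time protect C2 from base-induced ring opening.

Step 5
Reactants: 8 (2S,4S)-7,8,3',4'-tetrakis(benzyloxy)flavan-4-ol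
Product: 10 (2S)-7,8,3',4'-tetrakis(benzyloxy)flav-3-ene, via 4-mesylate 9 (not isolated)
Conditions: MsCl, Et3N (4 equiv), CH2Cl2, 0 °C to rt, dark; used without delay
Reagents that add atoms: none
Why: Dehydration by sulfonylation and elimination: the 4-mesylate of an alcohol benzylic to ring A and para to O7 ionises easily and loses H3 to the amine, giving the C3=C4 alkene conjugated with ring A in a basic medium that avoids acid-induced C2–O1 ionisation, while light is excluded because 2H-chromenes can racemise through photochemical ring opening.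

Step 6
Reactants: 10 (2S)-7,8,3',4'-tetrakis(benzyloxy)flav-3-ene
Product: 11 (2R,3S,4R)-3-bromo-7,8,3',4'-tetrakis(benzyloxy)flavan-4-ol (Br trans and 4-OH cis to the 2-aryl group; the C2 descriptor changes by priority only)
Conditions: NBS (1.05 equiv), NaHCO3 (0.2 equiv), THF–H2O (4:1), 0 °C, dark
Reagents that add atoms: N-bromosuccinimide O=C1CCC(=O)N1Br; water O
Why: Bromohydrin formation (halonium addition): bromine should add to the alkene face opposite the 2-aryl group and water should open the bromonium ion at benzylic C4, where ring A with O7 and O1 stabilises positive charge, from the other face, so C3–Br is set anti and C4–OH syn to the 2-aryl group.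

Step 7
Reactants: 11 (2R,3S,4R)-3-bromo-7,8,3',4'-tetrakis(benzyloxy)flavan-4-ol
Product: 12 (2R,3R,4R)-7,8,3',4'-tetrakis(benzyloxy)-3,4-epoxyflavan (oxirane cis to the 2-aryl group)
Conditions: NaH (1.2 equiv), THF, 0 °C; filtered through basic alumina and used at once
Reagents that add atoms: none
Why: Intramolecular Williamson etherification (3-exo-tet): the C4 alkoxide displaces the anti-periplanar bromide at C3 with inversion, which places the oxirane on the same face as the 2-aryl group, and the aprotic, acid-free medium preserves the labile benzylic epoxide.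

Step 8
Reactants: 12 (2R,3R,4R)-7,8,3',4'-tetrakis(benzyloxy)-3,4-epoxyflavan
Product: 13 (2R,3R,4S)-7,8,3',4'-tetrakis(benzyloxy)flavan-3,4-diol (tetra-O-benzyl isomelacacidin; 3-OH cis and 4-OH trans to the 2-aryl group)
Conditions: THF–H2O (3:1), NaH2PO4/Na2HPO4 buffer (pH 6), rt
Reagents that add atoms: water O
Why: Epoxide hydrolysis under near-neutral buffering: the benzylic C4–O bond opens and water adds at C4 on the face opposite the C3 oxygen and the 2-aryl group, whether the opening is concerted or passes through the ring-A-stabilised cation, which sets lower C4 trans to the 3-OH while C3 stays cis to the aryl group.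

Step 9
Reactants: 13 tetra-O-benzyl isomelacacidin
Product: 14 3,4-di-O-acetyl-7,8,3',4'-tetra-O-benzyl isomelacacidin (configuration of 13 unchanged)
Conditions: Ac2O, pyridine, DMAP (cat.), CH2Cl2, 0 °C to rt
Reagents that add atoms: acetic anhydride CC(=O)OC(C)=O
Why: Nucleophile-catalysed acylation of both secondary alcohols, which protects the benzylic alcohol from the brominating agent and removes the O–H groups that could bind trivalent titanium and quench the carbon radical in step 11; no stereocentre is involved.

Step 10
Reactants: 14 3,4-di-O-acetyl-7,8,3',4'-tetra-O-benzyl isomelacacidin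
Product: 15 6-bromo-3,4-di-O-acetyl-7,8,3',4'-tetra-O-benzyl isomelacacidin (Br on C6 of ring A)
Conditions: NBS (1.0 equiv), MeCN, 0 °C, dark
Reagents that add atoms: N-bromosuccinimide O=C1CCC(=O)N1Br
Why: Electrophilic aromatic bromination: C6 of ring A is ortho to O7 and para to O1, two meta-related donors that reinforce each other, and should be much more nucleophilic than C5 (para only to the twisted O8) or the singly activated ring B positions, so one equivalent of N-bromosuccinimide should brominate there, the site to be confirmed by the NOE between the remaining H5 singlet and H4.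

Step 11
Reactants: 12 (2R,3R,4R)-7,8,3',4'-tetrakis(benzyloxy)-3,4-epoxyflavan; 15 6-bromo-3,4-di-O-acetyl-7,8,3',4'-tetra-O-benzyl isomelacacidin
Product: 16 protected (4→6) dimer: the upper 7,8,3',4'-tetrakis(benzyloxy)flavan-3-ol unit (3-OH free, cis to the 2-aryl group) is bonded through C4, trans to that 3-OH, to C6 of the lower 3,4-di-O-acetyl tetra-O-benzyl isomelacacidin unit; all six stereocentres arranged as in 18
Conditions: NiCl2(dme) (10 mol%), 4,4'-di-tert-butyl-2,2'-bipyridine (10 mol%), Cp2TiCl2 (20 mol%), Mn powder (2.5 equiv), Et3N·HCl (1.2 equiv), DMPU, rt, argon; 12 (1.5 equiv) added slowly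
Reagents that add atoms: none
Why: Proposed new method: Cp2TiCl (trivalent titanium, formed from Cp2TiCl2 and Mn) should open epoxide 12 by electron transfer into the benzylic C4–O bond, giving a C4 radical stabilised by ring A (O7 para, O1 ortho) and a tetravalent titanium alkoxide at O3, while zerovalent nickel–bipyridine inserts into the C6–Br bond of 15, the resulting aryl–nickel captures the radical and reductive elimination from trivalent nickel forms C4–C6, with Mn turning over both metals and Et3N·HCl releasing the 3-OH. The closest known reaction type is the nickel/titanocene co-catalysed reductive arylation of epoxides with aryl bromides at the carbon that gives the more stable radical, which converts cyclic epoxides into trans-2-arylcycloalkanols, but a ring-fused, donor-substituted benzylic epoxide paired with an ortho-alkoxy aryl bromide has not been shown. No ring is closed and the oxirane is opened. Upper C4 is set by substrate control, since the titanoxy group at C3 and the 2-aryl group both lie on one face of ring C and the aryl–nickel should approach the planar radical from the other face, placing the new aryl trans to the 3-OH. The step needs that 3,4-trans selectivity together with opening at C4 and bonding at C6, and these follow from the shielded face, from benzylic radical stability and from the bromide, which also stops the reaction at the dimer. The medium is close to neutral, so the ionisable benzylic 4-acetate of 15 and the benzyl ethers should survive, and slow addition of 12 should keep radical dimerisation down.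

Step 12
Reactants: 16 protected (4→6) dimer with lower 3,4-diacetate
Product: 17 octa-O-benzyl (4→6) dimer with free upper 3-OH and free lower 3,4-diol (stereocentres as in 18)
Conditions: K2CO3 (cat.), MeOH–THF (1:1), rt
Reagents that add atoms: none
Why: Base-catalysed transesterification (methanolysis) cleaves both acetates at the acyl carbon, and since every phenol is still a benzyl ether no phenoxide can expel the C4 oxygen as a quinone methide, so lower C4 and the interflavan bond keep their configuration.

Step 13
Reactants: 17 octa-O-benzyl (4→6) dimer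
Product: 18 CNP0143773.2, the (4→6) dimer of two isomelacacidin-type units (upper unit (2R,3R,4S)-3,3',4',7,8-pentahydroxyflavan-4-yl, lower unit (2R,3R,4S)-3,3',4,4',7,8-hexahydroxyflavan, joined upper C4 to lower C6)
Conditions: H2 (1 atm), Pd(OH)2/C, THF–MeOH (1:1), rt, stopped at full conversion; filtration under argon, no acid, Sephadex LH-20 (MeOH)
Reagents that add atoms: none
Why: Catalytic hydrogenolysis over palladium removes the eight aryl benzyl ethers, which react far faster than the hindered secondary benzylic C4–OH, the two C2–O1 bonds or the C4–C6 bond in a neutral medium at one atmosphere, provided the reaction is stopped at full conversion and the air-sensitive catechols are handled without acid or base.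

Compound list
1 | 2,3,4-trihydroxyacetophenone (gallacetophenone) | CC(=O)c1ccc(O)c(O)c1O | starting material
2 | 3,4-bis(benzyloxy)-2-hydroxyacetophenone | CC(=O)c1ccc(OCc2ccccc2)c(OCc2ccccc2)c1O | intermediate
3 | N,N-dimethylformamide dimethyl acetal | COC(OC)N(C)C | starting material
4 | (E)-1-[3,4-bis(benzyloxy)-2-hydroxyphenyl]-3-(dimethylamino)prop-2-en-1-one (enaminone, not isolated) | CN(C)/C=C/C(=O)c1ccc(OCc2ccccc2)c(OCc2ccccc2)c1O | intermediate
5 | 7,8-bis(benzyloxy)chromone | O=c1ccoc2c(OCc3ccccc3)c(OCc3ccccc3)ccc12 | intermediate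
6 | 3,4-bis(benzyloxy)phenylboronic acid | OB(O)c1ccc(OCc2ccccc2)c(OCc2ccccc2)c1 | starting material
7 | (2S)-7,8,3',4'-tetrakis(benzyloxy)flavanone | c1ccc(COc2ccc([C@H]3Oc4c(ccc(OCc5ccccc5)c4OCc4ccccc4)C(=O)C3)cc2OCc2ccccc2)cc1 | intermediate
8 | (2S,4S)-7,8,3',4'-tetrakis(benzyloxy)flavan-4-ol (2,4-cis) | c1ccc(COc2ccc([C@H]3Oc4c(ccc(OCc5ccccc5)c4OCc4ccccc4)[C@@H](O)C3)cc2OCc2ccccc2)cc1 | intermediate
9 | 4-O-methanesulfonate of 8 (not isolated) | c1ccc(COc2ccc([C@H]3Oc4c(ccc(OCc5ccccc5)c4OCc4ccccc4)[C@@H](OS(C)(=O)=O)C3)cc2OCc2ccccc2)cc1 | intermediate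
10 | (2S)-7,8,3',4'-tetrakis(benzyloxy)flav-3-ene | c1ccc(COc2ccc([C@H]3Oc4c(ccc(OCc5ccccc5)c4OCc4ccccc4)C=C3)cc2OCc2ccccc2)cc1 | intermediate
11 | (2R,3S,4R)-3-bromo-7,8,3',4'-tetrakis(benzyloxy)flavan-4-ol (2,3-trans-3,4-trans bromohydrin) | c1ccc(COc2ccc([C@H]3Oc4c(ccc(OCc5ccccc5)c4OCc4ccccc4)[C@@H](O)[C@@H]3Br)cc2OCc2ccccc2)cc1 | intermediate
12 | (2R,3R,4R)-7,8,3',4'-tetrakis(benzyloxy)-3,4-epoxyflavan (oxirane cis to the 2-aryl group) | c1ccc(COc2ccc([C@H]3Oc4c(ccc(OCc5ccccc5)c4OCc4ccccc4)[C@H]4O[C@@H]34)cc2OCc2ccccc2)cc1 | intermediate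
13 | (2R,3R,4S)-7,8,3',4'-tetrakis(benzyloxy)flavan-3,4-diol (tetra-O-benzyl isomelacacidin, 2,3-cis-3,4-trans) | c1ccc(COc2ccc([C@H]3Oc4c(ccc(OCc5ccccc5)c4OCc4ccccc4)[C@H](O)[C@H]3O)cc2OCc2ccccc2)cc1 | intermediate
14 | 3,4-di-O-acetyl-7,8,3',4'-tetra-O-benzyl isomelacacidin | c1ccc(COc2ccc([C@H]3Oc4c(ccc(OCc5ccccc5)c4OCc4ccccc4)[C@H](OC(C)=O)[C@H]3OC(C)=O)cc2OCc2ccccc2)cc1 | intermediate
15 | 6-bromo-3,4-di-O-acetyl-7,8,3',4'-tetra-O-benzyl isomelacacidin | c1ccc(COc2ccc([C@H]3Oc4c(cc(Br)c(OCc5ccccc5)c4OCc4ccccc4)[C@H](OC(C)=O)[C@H]3OC(C)=O)cc2OCc2ccccc2)cc1 | intermediate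
16 | protected (4→6) dimer: octa-O-benzyl, lower 3,4-di-O-acetyl, upper 3-OH free | C(c5ccccc5)Oc1ccc([C@H]2Oc3c(ccc(OCc5ccccc5)c3OCc5ccccc5)[C@H](c3cc4c(c(OCc5ccccc5)c3OCc5ccccc5)O[C@H](c3ccc(OCc5ccccc5)c(OCc5ccccc5)c3)[C@H](OC(C)=O)[C@H]4OC(C)=O)[C@H]2O)cc1OCc5ccccc5 | intermediate
17 | octa-O-benzyl (4→6) dimer with free upper 3-OH and lower 3,4-diol | C(c5ccccc5)Oc1ccc([C@H]2Oc3c(ccc(OCc5ccccc5)c3OCc5ccccc5)[C@H](c3cc4c(c(OCc5ccccc5)c3OCc5ccccc5)O[C@H](c3ccc(OCc5ccccc5)c(OCc5ccccc5)c3)[C@H](O)[C@H]4O)[C@H]2O)cc1OCc5ccccc5 | intermediate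
18 | CNP0143773.2, isomelacacidin-type (4→6) dimer | Oc1ccc([C@H]2Oc3c(ccc(O)c3O)[C@H](c3cc4c(c(O)c3O)O[C@H](c3ccc(O)c(O)c3)[C@H](O)[C@H]4O)[C@H]2O)cc1O | target

Total steps: 13. Longest linear sequence: 13 steps (1 to 18). The batch of epoxide 12 is divided, one part going on through 13, 14 and 15 and the other entering step 11 directly.

Steps most likely to fail

1. Step 11. The C4 radical may dimerise, be reduced to the 4-unsubstituted flavan-3-ol or be deoxygenated back to chromene 10 faster than the hindered ortho-benzyloxy aryl–nickel captures it, and the facial selectivity at C4 is untested. The fallback uses known polar chemistry with the lower unit as a site-defined nucleophile. It sets out from diol 13: TBSOTf and 2,6-lutidine in CH2Cl2 should give the 3,4-bis(tert-butyldimethylsilyl) ether F1, and NBS in MeCN its 6-bromide F2. Bromine–lithium exchange with t-BuLi in THF at −78 °C gives the aryllithium F3, which in the presence of BF3·OEt2 opens epoxide 12 at benzylic C4 with inversion (organolithium/BF3 opening of an epoxide) to the 3,4-trans coupled bis-silyl ether F4. TBAF in THF removes both silyl groups and the route is rejoined at triol 17.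

2. Step 3. The electron-rich chromone may insert slowly while the electron-rich boronic acid protodeboronates, or the enantioselectivity may be too low. The fallback sets out from acetophenone 2: Claisen–Schmidt condensation with commercial 3,4-bis(benzyloxy)benzaldehyde (KOH, EtOH) should give the 2'-hydroxychalcone F5, and NaOAc in refluxing EtOH the racemic flavanone F6 by oxa-Michael cyclisation. Kinetic resolution by asymmetric transfer hydrogenation with RuCl(p-cymene)[(S,S)-TsDPEN] in HCO2H–Et3N, stopped near half conversion, should reduce the 2S enantiomer selectively to the (2S,4S)-flavan-4-ol, which is compound 8, where the route is rejoined. The unreacted 2R ketone is separated, and the catalyst antipode is matched in a trial run.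

3. Step 6. Water may attack an open C4 cation on both faces, the electron-rich arenes may be brominated in competition, and the chromene may lose optical purity or decompose before it reacts.

Further compounds
F1 | step 11 | 3,4-bis-O-(tert-butyldimethylsilyl)-7,8,3',4'-tetra-O-benzyl isomelacacidin | c1ccc(COc2ccc([C@H]3Oc4c(ccc(OCc5ccccc5)c4OCc4ccccc4)[C@H](O[Si](C)(C)C(C)(C)C)[C@H]3O[Si](C)(C)C(C)(C)C)cc2OCc2ccccc2)cc1
F2 | step 11 | 6-bromo derivative of F1 | c1ccc(COc2ccc([C@H]3Oc4c(cc(Br)c(OCc5ccccc5)c4OCc4ccccc4)[C@H](O[Si](C)(C)C(C)(C)C)[C@H]3O[Si](C)(C)C(C)(C)C)cc2OCc2ccccc2)cc1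
F3 | step 11 | 6-lithio derivative of F1 (aryllithium) | c1ccc(COc2ccc([C@H]3Oc4c(cc([Li])c(OCc5ccccc5)c4OCc4ccccc4)[C@H](O[Si](C)(C)C(C)(C)C)[C@H]3O[Si](C)(C)C(C)(C)C)cc2OCc2ccccc2)cc1
F4 | step 11 | octa-O-benzyl (4→6) dimer with lower 3,4-bis-O-(tert-butyldimethylsilyl) groups and free upper 3-OH | C(c5ccccc5)Oc1ccc([C@H]2Oc3c(ccc(OCc5ccccc5)c3OCc5ccccc5)[C@H](c3cc4c(c(OCc5ccccc5)c3OCc5ccccc5)O[C@H](c3ccc(OCc5ccccc5)c(OCc5ccccc5)c3)[C@H](O[Si](C)(C)C(C)(C)C)[C@H]4O[Si](C)(C)C(C)(C)C)[C@H]2O)cc1OCc5ccccc5
F5 | step 3 | (E)-1-[3,4-bis(benzyloxy)-2-hydroxyphenyl]-3-[3,4-bis(benzyloxy)phenyl]prop-2-en-1-one (2'-hydroxychalcone) | O=C(/C=C/c1ccc(OCc2ccccc2)c(OCc2ccccc2)c1)c1ccc(OCc2ccccc2)c(OCc2ccccc2)c1O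
F6 | step 3 | racemic 7,8,3',4'-tetrakis(benzyloxy)flavanone | O=C1CC(c2ccc(OCc3ccccc3)c(OCc3ccccc3)c2)Oc2c1ccc(OCc1ccccc1)c2OCc1ccccc1
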